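I cannot read how long target lives from its falling curve, since that curve is what is made minus what is lost. So I watch the sum of target and starting material, which the making step leaves unchanged.

You take over these flasks:

all flasks: starting material 0.098 M; protic impurity 0.0196 M
- red: reagent 0.74 equiv; run made earlier
- teal: reagent 3.1 equiv; run made earlier
- violet: reagent 7 equiv; run made earlier
- noon: reagent 1.00 equiv; time 1.0 h
- midnight: reagent 2.00 equiv; time 1.0 h
- autumn: reagent 4.00 equiv; time 1.0 h
- dusk: reagent 8.00 equiv; time 1.0 h

| run | time / min | target / % | starting material / % |
|---|---|---|---|
| red | 5.00 | 4.6 | 75.3 |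
| red | 10.0 | 8.9 | 70.2 |
| red | 15.0 | 11.5 | 67.1 |
| red | 30.0 | 17.9 | 59.2 |
| red | 60.0 | 24.2 | 48.2 |
| teal | 12.0 | 13.4 | 60.7 |
| teal | 25.0 | 17.5 | 48.2 |
| teal | 40.0 | 15.2 | 40.2 |
| teal | 50.0 | 13.7 | 35.2 |
| teal | 60.0 | 11.8 | 32.7 |
| violet | 5.00 | 11.7 | 65.8 |
| violet | 15.0 | 13.0 | 50.5 |
| violet | 30.0 | 8.3 | 37.7 |
| violet | 40.0 | 6.5 | 29.8 |
| violet | 60.0 | 4.1 | 24.6 |

(scatter of a reading: 0.5 percentage points)

* amount of target at the end, in percent of the starting material charged for noon, midnight, autumn, dusk, in this order
* how the row runs (falls, then rises / rises all the way / falls all the way / hardly changes / rises, then falls)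

- the numbers in the tables scatter with a standard deviation of 0.5 percentage points
- "hardly changes" means that all values lie within two and a half points (for a concentration: within two and a half percent of the largest)

In the violet run I take the early loss, which matches the protic impurity at 20.0% of the starting material charged, as over by 15.0 min. From there to 30.0 min the sum falls by 17 percentage points while target averages 10.7%. Reagent is in large excess there, so the loss is pseudo-first-order in target, with a half-life of 6.33 min. I carry this over as the target half-life at noon's charge, 44.3 min: the half-life in a flask, scaled to the noon charge by multiplying by its equivalents. The teal run gives 51.2 min, but I keep the violet figure, from the higher excess.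

When you come, noon will have had 1.35 half-lives and dusk 10.8, so I commit to a row that falls from near the red 24.2%. Add no reagent: at dusk's charge target has 5.54 min, shorter than noon's.

The forecast gives 24.5%, 18%, 9% and 3.3%, a row that falls all the way: “More reagent therefore favours over-reaction”.

The flasks give 23.4%, 17.7%, 8.66% and 2.96%, a row that falls all the way.

    reagent + target → over-reaction product (k = 0.170 M⁻¹ min⁻¹)
    starting material + reagent → target, rate k2*[starting material]^2*[reagent]^0.5 (k = 0.610 M⁻¹·⁵ min⁻¹)
    starting material + protic impurity → quenched substrate (k = 9.90 M⁻¹ min⁻¹)

In noon, with reagent held at its charge, the half-life of target by over-reaction is 41.6 min against my 44.3 min, and target is made 3.28 times faster than it is used up at 0.318 h, a ratio that stands at 1.33 at 1.00 h. Scaled by the equivalents with reagent held at its charge, that half-life gives dusk 11.5 half-lives in the hour against my 10.8, and dusk holds 2.96% of target beside 53.9% of over-reaction product at 1.00 h.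

All runs are calculated for substances that don't exist, and the scatter is random.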